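**Plan**

- Numbering of the bicycle: C1 is the methylated bridgehead, C2 carries aryl and methyl, C5 is the bridgehead CH, and C6 is the cyclopropane CH2.
- Retrosynthesis first removes the two aryl C–Br bonds and puts the phenol back as its methyl ether. It then cuts C1–C6 and C2–CH3 together: a quaternary benzylic C2 bonded to cyclopropane carbon C1, with C6 spanning C1 and C5, is a cyclopropylcarbinyl cation quenched by methyl, and that cation comes from a C5–CH2X homoallyl unit with an aryl-bearing C1=C2 double bond.
- The remaining cuts are aryl–C2 (coupling of an enol triflate) and C5–C6 (conjugate addition of a hydroxymethyl equivalent to 2-methylcyclopentenone).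
- Forward: the five-membered ring is bought; C5–C6 is made first, the aryl group is joined next, CH2Si becomes CH2OMs, the three-membered ring closes together with methylation of C2, and the phenol is freed and dibrominated last.
- Stereochemistry: C5 comes from the chiral copper catalyst; C1 follows from C5 because the cyclopropane can only be cis-fused; C2 follows from methyl delivery anti to the new C1–C6 bond.

Key step: step 5

Assumption: the sense of induction of the chiral copper catalyst with this silylmethyl Grignard reagent cannot be predicted, so the ligand antipode that gives the (S) configuration at the carbon receiving the CH2Si group is the one used.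

**Route**

Step 1
Reactants: 1 (chloromethyl)dimethyl(propan-2-yloxy)silane; 2 2-methylcyclopent-2-en-1-one
Product: 5 (3S)-3-{[dimethyl(propan-2-yloxy)silyl]methyl}-2-methylcyclopent-1-en-1-yl trifluoromethanesulfonate, via silylmethyl Grignard reagent 3 (not isolated), via chloromagnesium enolate 4 (not isolated)
Conditions: Mg, BrCH2CH2Br (cat.), Et2O, reflux; then added to 2, Cu(OTf)2 (5 mol %), chiral imidazolinium salt (NHC precursor, 6 mol %), Et2O, −30 °C; then Comins' reagent, THF, −30 °C → rt
Reagents that add atoms: Comins' reagent, N-(5-chloropyridin-2-yl)-1,1,1-trifluoro-N-(trifluoromethylsulfonyl)methanesulfonamide, FC(F)(F)S(=O)(=O)N(c1ccc(Cl)cn1)S(=O)(=O)C(F)(F)F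
Why: Copper-catalysed asymmetric conjugate addition of a Grignard reagent to an α-substituted cyclic enone followed by O-triflation of the regiodefined magnesium enolate: the chiral NHC–copper complex differentiates the enone faces so that the silylmethyl group is delivered to give the (S) centre, and trapping on oxygen locks the double bond between the former carbonyl carbon and the methyl-bearing carbon.

Step 2
Reactants: 5 (3S)-3-{[dimethyl(propan-2-yloxy)silyl]methyl}-2-methylcyclopent-1-en-1-yl trifluoromethanesulfonate; 6 (2-methoxy-4-methylphenyl)boronic acid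
Product: 7 {[(1S)-3-(2-methoxy-4-methylphenyl)-2-methylcyclopent-2-en-1-yl]methyl}dimethyl(propan-2-yloxy)silane
Conditions: Pd(OAc)2 (3 mol %), SPhos (6 mol %), K3PO4·H2O, 1,4-dioxane, 70 °C
Reagents that add atoms: none
Why: Suzuki–Miyaura coupling of an enol triflate with an arylboronic acid, for which a bulky biarylphosphine ligand overcomes the ortho substituents on both partners; the stereocentre is not involved, and any exchange of the isopropoxysilane to silanol is harmless because both are oxidised in step 3.

Step 3
Reactants: 7 {[(1S)-3-(2-methoxy-4-methylphenyl)-2-methylcyclopent-2-en-1-yl]methyl}dimethyl(propan-2-yloxy)silane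
Product: 8 [(1S)-3-(2-methoxy-4-methylphenyl)-2-methylcyclopent-2-en-1-yl]methanol
Conditions: 30 % H2O2, KF, KHCO3, THF/MeOH (1:1), rt → 40 °C
Reagents that add atoms: hydrogen peroxide, OO
Why: Tamao oxidation: fluoride-activated silicon adds hydroperoxide and the CH2 group migrates from silicon to oxygen, while basic hydrogen peroxide does not attack the unactivated tetrasubstituted double bond or the stereocentre.

Step 4
Reactants: 8 [(1S)-3-(2-methoxy-4-methylphenyl)-2-methylcyclopent-2-en-1-yl]methanol
Product: 9 [(1S)-3-(2-methoxy-4-methylphenyl)-2-methylcyclopent-2-en-1-yl]methyl methanesulfonate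
Conditions: MsCl, Et3N, CH2Cl2, −10 → 0 °C; cold aqueous wash, used crude
Reagents that add atoms: methanesulfonyl chloride, CS(=O)(=O)Cl
Why: Mesylation of a primary alcohol through sulfene under cold amine-buffered conditions; the homoallylic sulfonate is taken on crude after a cold aqueous wash so that it cannot ionise on silica.

Step 5
Reactants: 9 [(1S)-3-(2-methoxy-4-methylphenyl)-2-methylcyclopent-2-en-1-yl]methyl methanesulfonate
Product: 11 (1S,2R,5R)-2-(2-methoxy-4-methylphenyl)-1,2-dimethylbicyclo[3.1.0]hexane, via cyclopropylcarbinyl cation aluminate ion pair 10 (not isolated)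
Conditions: AlMe3 (4 equiv, hexanes), CH2Cl2, −78 °C → rt; aq. Rochelle salt
Reagents that add atoms: trimethylaluminium, C[Al](C)C
Why: Proposed new method: AlMe3 binds the sulfonate and, assisted by the electron-rich tetrasubstituted aryl-alkene, C1 displaces the mesylate from C6 in a 3-exo-tet closure that makes the C1–C6 bond and the cyclopropane, which leaves the tertiary, benzylic cyclopropylcarbinyl cation 10 paired with a methylaluminate that hands a methyl group to C2. The closest known reaction types are the homoallyl-to-cyclopropylcarbinyl (i-steroid) ionisation of homoallylic sulfonates, the C-methylation of tertiary benzylic cations by trimethylaluminium, and organoaluminium-promoted ionisation of sulfonates with alkyl transfer as in the aluminium-mediated Beckmann rearrangement; their union on a primary mesylate is untested. C1 is controlled by C5, because the CH2 group can only reach the alkene face on which it sits, so the ring fusion is necessarily cis. C2 is controlled by the bridged cation, which shields the face bearing C6, so methyl enters anti to the C1–C6 bond (as nucleophiles enter i-steroid cations) and the aryl group ends cis to C6. The step needs methyl capture at C2 in preference to attack at C6 or C5 (homoallyl or ring-enlarged products), proton loss from C3, and four-membered-ring closure. The o-anisyl-stabilised tertiary centre localises the charge at C2, closure through C2 would leave a non-benzylic cation, and low temperature with excess AlMe3 favours irreversible methyl transfer over elimination.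

Step 6
Reactants: 11 (1S,2R,5R)-2-(2-methoxy-4-methylphenyl)-1,2-dimethylbicyclo[3.1.0]hexane
Product: 12 2-[(1S,2R,5R)-1,2-dimethylbicyclo[3.1.0]hexan-2-yl]-5-methylphenol
Conditions: NaSEt (5 equiv), DMF, 140 °C; sat. aq. NH4Cl work-up
Reagents that add atoms: none
Why: Nucleophilic (SN2) O-demethylation of the aryl methyl ether by ethanethiolate in hot DMF, a purely basic method that spares the cyclopropane, which would open under the Lewis or protic acids otherwise used for ether cleavage; the quaternary centres cannot epimerise.

Step 7
Reactants: 12 2-[(1S,2R,5R)-1,2-dimethylbicyclo[3.1.0]hexan-2-yl]-5-methylphenol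
Product: 13 2,4-dibromo-6-[(1S,2R,5R)-1,2-dimethylbicyclo[3.1.0]hexan-2-yl]-3-methylphenol
Conditions: NBS (2.05 equiv, recrystallised), NaHCO3, MeCN, −20 → 0 °C, dark
Reagents that add atoms: N-bromosuccinimide, O=C1CCC(=O)N1Br
Why: Electrophilic aromatic bromination of the phenol with NBS, which occurs para and then at the one free ortho position because the other ortho carbon carries the bicycle, while bicarbonate and low temperature keep the medium free of acid that would let the phenol oxygen open the cyclopropane.

**Compound list**

1 | (chloromethyl)dimethyl(propan-2-yloxy)silane | CC(C)O[Si](C)(C)CCl | starting material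
2 | 2-methylcyclopent-2-en-1-one | CC1=CCCC1=O | starting material
3 | {[dimethyl(propan-2-yloxy)silyl]methyl}magnesium chloride | CC(C)O[Si](C)(C)C[Mg]Cl | intermediate (not isolated)
4 | chloromagnesium (3S)-3-{[dimethyl(propan-2-yloxy)silyl]methyl}-2-methylcyclopent-1-en-1-olate | Cl[Mg]OC1=C(C)[C@@H](C[Si](C)(C)OC(C)C)CC1 | intermediate (not isolated)
5 | (3S)-3-{[dimethyl(propan-2-yloxy)silyl]methyl}-2-methylcyclopent-1-en-1-yl trifluoromethanesulfonate | FC(F)(F)S(=O)(=O)OC1=C(C)[C@@H](C[Si](C)(C)OC(C)C)CC1 | intermediate
6 | (2-methoxy-4-methylphenyl)boronic acid | COc1cc(C)ccc1B(O)O | starting material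
7 | {[(1S)-3-(2-methoxy-4-methylphenyl)-2-methylcyclopent-2-en-1-yl]methyl}dimethyl(propan-2-yloxy)silane | COc1cc(C)ccc1C2=C(C)[C@@H](C[Si](C)(C)OC(C)C)CC2 | intermediate
8 | [(1S)-3-(2-methoxy-4-methylphenyl)-2-methylcyclopent-2-en-1-yl]methanol | COc1cc(C)ccc1C2=C(C)[C@@H](CO)CC2 | intermediate
9 | [(1S)-3-(2-methoxy-4-methylphenyl)-2-methylcyclopent-2-en-1-yl]methyl methanesulfonate | COc1cc(C)ccc1C2=C(C)[C@@H](COS(C)(=O)=O)CC2 | intermediate
10 | 2-(2-methoxy-4-methylphenyl)-1-methylbicyclo[3.1.0]hexan-2-ylium methanesulfonato(trimethyl)aluminate ion pair (cis-fused cyclopropane, C5 as in 9) | COc1cc(C)ccc1[C+]2CC[C@@H]3C[C@@]32C.C[Al-](C)(C)OS(C)(=O)=O | intermediate (not isolated)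
11 | (1S,2R,5R)-2-(2-methoxy-4-methylphenyl)-1,2-dimethylbicyclo[3.1.0]hexane | COc1cc(C)ccc1[C@]2(C)CC[C@@H]3C[C@@]32C | intermediate
12 | 2-[(1S,2R,5R)-1,2-dimethylbicyclo[3.1.0]hexan-2-yl]-5-methylphenol | Cc1ccc([C@]2(C)CC[C@@H]3C[C@@]32C)c(O)c1 | intermediate
13 | 2,4-dibromo-6-[(1S,2R,5R)-1,2-dimethylbicyclo[3.1.0]hexan-2-yl]-3-methylphenol | Cc1c(Br)cc([C@]2(C)CC[C@@H]3C[C@@]32C)c(O)c1Br | target

**Step count**

Total steps: 7. Longest linear sequence: 7 steps (from 1 and 2 to 13); boronic acid 6 enters as bought.

**Steps most likely to fail**

Step 5. The aluminium Lewis acid may be too weak to ionise a primary sulfonate. Alternatively the cation may be lost by proton elimination from C3, by methyl delivery to C6 with return to the cyclopentene skeleton, or by unselective attack on the two faces of C2. A co-Lewis acid such as Me2AlCl would be tried first, but the real fallback separates ring closure from methylation with known reactions; it sets out from 9 and returns at 11. Mesylate 9 is solvolysed under buffered i-steroid conditions (NaHCO3, aqueous acetone, 50–60 °C), where water captures the cation at C2 anti to the new C1–C6 bond and should give the tertiary cyclopropylcarbinol (1S,2S,5R)-2-(2-methoxy-4-methylphenyl)-1-methylbicyclo[3.1.0]hexan-2-ol F1. This tertiary benzylic alcohol is then C-methylated with excess AlMe3 in CH2Cl2 or toluene, or with dimethyltitanium dichloride at −30 °C, the known SN1 methylation of tertiary benzylic alcohols, to give 11.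

Step 1. The bulky, oxygen-bearing silylmethyl nucleophile may add with poor facial selectivity, 1,2-addition may compete, or O-triflation of the magnesium enolate may be slow. The fallback replaces catalyst control by resolution; it sets out from 1 and 2 and returns at 8. The Grignard reagent 3 is added to 2 under achiral copper catalysis (CuI, THF, −30 °C), and the racemic enolate rac-chloromagnesium 3-{[dimethyl(propan-2-yloxy)silyl]methyl}-2-methylcyclopent-1-en-1-olate F2 is triflated as before to rac-3-{[dimethyl(propan-2-yloxy)silyl]methyl}-2-methylcyclopent-1-en-1-yl trifluoromethanesulfonate F3. Coupling with 6 as in step 2 gives rac-{[3-(2-methoxy-4-methylphenyl)-2-methylcyclopent-2-en-1-yl]methyl}dimethyl(propan-2-yloxy)silane F4, and Tamao oxidation as in step 3 gives rac-[3-(2-methoxy-4-methylphenyl)-2-methylcyclopent-2-en-1-yl]methanol F5. F5 is separated by preparative chromatography on a chiral stationary phase, and the (S)-enantiomer is 8.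

Step 7. Traces of acid or the brominating agent may trigger opening of the cyclopropane by the neighbouring phenol oxygen, or the second bromination at the carbon flanked by OH and CH3 may stall or overshoot. The fallback stages the two brominations with different reagents; it sets out from 12 and returns at 13. One equivalent of NBS at −40 °C in buffered MeCN should brominate only the para position and give 4-bromo-2-[(1S,2R,5R)-1,2-dimethylbicyclo[3.1.0]hexan-2-yl]-5-methylphenol F6, which is isolated. The ortho bromine is then introduced under amine-buffered, ortho-selective conditions (t-BuNH2, Br2, toluene, −78 °C, through the N-bromoamine) to give 13.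

**Further compounds**

F1 | step 5 | (1S,2S,5R)-2-(2-methoxy-4-methylphenyl)-1-methylbicyclo[3.1.0]hexan-2-ol | COc1cc(C)ccc1[C@]2(O)CC[C@@H]3C[C@@]32C
F2 | step 1 | rac-chloromagnesium 3-{[dimethyl(propan-2-yloxy)silyl]methyl}-2-methylcyclopent-1-en-1-olate | Cl[Mg]OC1=C(C)C(C[Si](C)(C)OC(C)C)CC1
F3 | step 1 | rac-3-{[dimethyl(propan-2-yloxy)silyl]methyl}-2-methylcyclopent-1-en-1-yl trifluoromethanesulfonate | FC(F)(F)S(=O)(=O)OC1=C(C)C(C[Si](C)(C)OC(C)C)CC1
F4 | step 1 | rac-{[3-(2-methoxy-4-methylphenyl)-2-methylcyclopent-2-en-1-yl]methyl}dimethyl(propan-2-yloxy)silane | COc1cc(C)ccc1C2=C(C)C(C[Si](C)(C)OC(C)C)CC2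
F5 | step 1 | rac-[3-(2-methoxy-4-methylphenyl)-2-methylcyclopent-2-en-1-yl]methanol | COc1cc(C)ccc1C2=C(C)C(CO)CC2
F6 | step 7 | 4-bromo-2-[(1S,2R,5R)-1,2-dimethylbicyclo[3.1.0]hexan-2-yl]-5-methylphenol | Cc1c(Br)cc([C@]2(C)CC[C@@H]3C[C@@]32C)c(O)c1
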